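**Retrosynthetic overview**

1. Endgame: the three oxygens differ by origin. C6–O arrives as a benzyl ether, C4–O as the alcohol released from a lactone, and C2–CH2OH comes from a late Morita–Baylis–Hillman reaction, so the isobutyrate and the (E)-4-hydroxy-2-methylbut-2-enoate go on one after the other.
2. Enabling feature: in the cyclohex-2-en-1-one ring the carbonyl carbon C1 and the oxygen-bearing C4 are 1,4-related across the C2=C3 double bond. This is the retron of a 2-pyranone [4+2] adduct, a 2-oxabicyclo[2.2.2]oct-5-en-3-one whose O–C(=O) bridge spans C4 and C1 (C4–O is the pyranone ring oxygen).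
3. Key disconnection: C1–C6 and C4–C5, by an inverse-electron-demand Diels–Alder reaction of methyl 2-oxo-2H-pyran-3-carboxylate with benzyl (E)-3-methylbut-1-enyl ether under a chiral Cu(OTf)2/bis(oxazoline) catalyst. Two flat, achiral partners give the carbocycle, the alkene position and the C4, C5 and C6 stereocenters in one step.
4. Unmasking: the two carboxyl carbons left on C1 (lactone bridge and ester) are removed by saponification and anodic oxidative bis-decarboxylation, which turns C1 into the enone carbonyl.
5. Ring order: only the carbocycle is built (step 3); the pyranone ring survives as a temporary lactone bridge that is opened in step 4.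

Key step: step 3

Remarks on the chemistry:
- Locants C1–C6 refer throughout to the cyclohex-2-en-1-one ring of the target (C1 carbonyl, C2 bearing CH2OH, C4 O-isobutyryl, C5 isopropyl, C6 O-acyl).
- The sense of induction of the Cu(OTf)2/bis(oxazoline) complex with this diene/dienophile pair is not asserted. The two ligand enantiomers are equally available, and the choice changes nothing else.

**Route**

Step 1
Reactants: 1 3-methylbut-1-yne; 2 pinacolborane
Product: 3 2-[(E)-3-methylbut-1-en-1-yl]-4,4,5,5-tetramethyl-1,3,2-dioxaborolane
Conditions: Cp2Zr(H)Cl (5 mol %), Et3N (10 mol %), neat, sealed tube, 60 °C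
Reagents that add atoms: none
Why: Zirconocene hydride-catalysed hydroboration adds H–B syn and anti-Markovnikov across the terminal alkyne, so only the (E)-alkenylboronate should form.

Step 2
Reactants: 3 (E)-alkenylboronate; 4 benzyl alcohol
Product: 5 benzyl (E)-3-methylbut-1-en-1-yl ether
Conditions: Cu(OAc)2 (2 equiv), Et3N (4 equiv), BnOH (excess, as solvent), rt; chromatography on Et3N-deactivated silica
Reagents that add atoms: none
Why: Chan–Lam–Evans-type oxidative C–O coupling, in which boron-to-copper transmetalation and C–O reductive elimination proceed with retention at the sp2 carbon, so the E geometry is carried into the enol ether.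

Step 3
Reactants: 5 benzyl (E)-3-methylbut-1-en-1-yl ether; 6 methyl 2-oxo-2H-pyran-3-carboxylate
Product: 7 methyl (1S,4R,7S,8R)-8-(benzyloxy)-7-isopropyl-3-oxo-2-oxabicyclo[2.2.2]oct-5-ene-4-carboxylate (benzyloxy endo, syn to the C5=C6 bridge; isopropyl exo, syn to the lactone bridge)
Conditions: Cu(OTf)2 (10 mol %), 2,2'-isopropylidenebis(4-tert-butyl-2-oxazoline) (11 mol %, enantiomer chosen for the drawn configuration of 7), 4 Å MS, CH2Cl2, −20 °C → rt, 5 (1.5 equiv)
Reagents that add atoms: none
Why: The ester and lactone carbonyls of 6 chelate the chiral divalent copper bis(oxazoline) Lewis acid, which lowers the LUMO of the pyranone diene and lets the electron-rich enol ether 5 add across C3 and C6 in a concerted but asynchronous inverse-electron-demand Diels–Alder reaction, forming the C1–C6 and C4–C5 bonds of the future cyclohexenone and leaving the alkene at C2=C3. The closest known reaction type is the chiral Lewis acid-catalysed [4+2] cycloaddition of 3-alkoxycarbonyl-2-pyranones with vinyl ethers and silyl enol ethers. The single new ring, the carbocycle, is closed by intermolecular suprafacial [4+2] cycloaddition, while the pyranone ring is kept as the O–C(=O) bridge. Regiochemistry follows from polarisation (the nucleophilic β-carbon of the enol ether bonds to the electrophilic C6 of the pyranone, the oxygen-bearing carbon to C3), the trans relation of benzyloxy and isopropyl from the E geometry of 5, and the cis relation of isopropyl to the bridging oxygen from the endo orientation of the alkoxy group that is usual for enol ethers with this diene. Absolute configuration at all four stereocenters is set by the bis(oxazoline) ligand, which shields one face of the chelated, planar pyranone. The step therefore needs regio-, endo- and facial selectivity, secured by the 3-ester (polarisation and two-point binding), by the defined E-enol ether, and by staying at or below room temperature, which also prevents retro-[4+2] loss of CO2 from 7.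

Step 4
Reactants: 7 bicyclic lactone ester
Product: 8 (4S,5S,6R)-6-(benzyloxy)-4-hydroxy-5-isopropylcyclohex-2-ene-1,1-dicarboxylic acid
Conditions: LiOH (8 equiv), THF/MeOH/H2O, 0 → 45 °C; then 1 M HCl to pH 2–3 at 0 °C, used without delay
Reagents that add atoms: lithium hydroxide, [Li+].[OH-] (its oxygen ends in the two carboxyl groups)
Why: Saponification, in which hydroxide opens the strained bridging lactone by acyl–oxygen cleavage (the C4–O bond and its configuration are kept) and hydrolyses the methyl ester, giving a malonic acid whose quaternary C1 can neither enolise nor eliminate.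

Step 5
Reactants: 8 malonic acid
Product: 10 (4S,5S,6R)-6-(benzyloxy)-4-hydroxy-5-isopropylcyclohex-2-en-1-one, via dimethyl ketal 9 (not isolated)
Conditions: graphite anode, graphite cathode, undivided cell, constant current (about 10 mA cm−2, 4.5–5 F mol−1), NH3 (7 M in MeOH), MeOH, rt; then 1 M HCl, THF, rt
Reagents that add atoms: methanol, CO (the two methoxy groups of 9); water, O (the carbonyl oxygen of 10)
Why: Hofer–Moest (non-Kolbe) anodic oxidative bis-decarboxylation of a disubstituted malonic acid, in which each carboxylate loses two electrons and CO2 and the cations are trapped by methanol to give the ketal that mild acid hydrolyses to the conjugated enone; methanol capture at the remote allyl terminus in the second stage converges on the same enone after hydrolysis and β-elimination, the benzyl ether and the alcohol lie above the working potential, and no stereocenter is touched (C6, now α to the ketone, already has the thermodynamically preferred trans arrangement to the isopropyl group).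

Step 6
Reactants: 10 hydroxy enone
Product: 11 (4S,5S,6R)-6-(benzyloxy)-4-(isobutyryloxy)-5-isopropylcyclohex-2-en-1-one
Conditions: isobutyric anhydride (1.5 equiv), pyridine, DMAP (0.1 equiv), CH2Cl2, 0 °C → rt
Reagents that add atoms: isobutyric anhydride, CC(C)C(=O)OC(=O)C(C)C
Why: DMAP-catalysed acylation of the only free hydroxyl (the secondary allylic C4–OH), which affects no stereocenter.

Step 7
Reactants: 11 benzyl ether
Product: 12 (4S,5R,6R)-6-hydroxy-4-(isobutyryloxy)-5-isopropylcyclohex-2-en-1-one (same spatial arrangement as 11; the C5 descriptor changes only through the priority rules)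
Conditions: BCl3 (1 M in CH2Cl2, 2.5 equiv), pentamethylbenzene (3 equiv), CH2Cl2, −78 °C; MeOH quench at −78 °C, then aq. NaHCO3
Reagents that add atoms: none
Why: Lewis acid debenzylation, in which BCl3 chelated between the ketone and the ether oxygen ionises the benzyl–O bond and pentamethylbenzene captures the benzyl cation, so the C6–O bond and its configuration are untouched and the isobutyrate survives at −78 °C.

Step 8
Reactants: 13 2-[(tert-butyldimethylsilyl)oxy]acetaldehyde; 14 ethyl 2-(triphenyl-λ5-phosphanylidene)propanoate
Product: 15 ethyl (E)-4-[(tert-butyldimethylsilyl)oxy]-2-methylbut-2-enoate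
Conditions: CH2Cl2, rt
Reagents that add atoms: none
Why: Wittig olefination with a stabilised α-methyl ylide, which should give the (E)-trisubstituted enoate with high selectivity.

Step 9
Reactants: 15 ethyl ester
Product: 16 (E)-4-[(tert-butyldimethylsilyl)oxy]-2-methylbut-2-enoic acid
Conditions: LiOH·H2O (3 equiv), THF/MeOH/H2O, rt; then 1 M HCl to pH 4 at 0 °C
Reagents that add atoms: lithium hydroxide, [Li+].[OH-]
Why: Ester saponification under conditions that a primary tert-butyldimethylsilyl ether should tolerate, with only a brief, cold, weakly acidic work-up.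

Step 10
Reactants: 12 α-hydroxy ketone; 16 silyloxy tiglic acid
Product: 17 (4S,5S,6R)-6-{[(E)-4-[(tert-butyldimethylsilyl)oxy]-2-methylbut-2-enoyl]oxy}-4-(isobutyryloxy)-5-isopropylcyclohex-2-en-1-one
Conditions: DCC (1.6 equiv), DMAP (0.3 equiv), 16 (1.5 equiv), CH2Cl2, 0 °C → rt
Reagents that add atoms: none
Why: Steglich esterification at the oxygen of the α-hydroxy ketone, which leaves the C6 configuration unchanged (it is also the thermodynamic one), while the 1,3-trans C4 ester cannot migrate.

Step 11
Reactants: 17 enone diester
Product: 18 (4S,5S,6R)-6-{[(E)-4-[(tert-butyldimethylsilyl)oxy]-2-methylbut-2-enoyl]oxy}-2-(hydroxymethyl)-4-(isobutyryloxy)-5-isopropylcyclohex-2-en-1-one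
Conditions: aq. HCHO (37 %, 4 equiv), DMAP (0.2 equiv), THF/H2O, rt
Reagents that add atoms: formaldehyde, C=O
Why: Morita–Baylis–Hillman reaction, in which reversible conjugate addition of DMAP at C3, aldol reaction of the enolate with formaldehyde at C2 and E1cB loss of DMAP restore the C2=C3 bond with the hydroxymethyl group in place; the trisubstituted tiglate is not a competent acceptor and no stereocenter is formed.

Step 12
Reactants: 18 silyl ether
Product: 19 target, (4S,5S,6R)-6-{[(E)-4-hydroxy-2-methylbut-2-enoyl]oxy}-2-(hydroxymethyl)-4-(isobutyryloxy)-5-isopropylcyclohex-2-en-1-one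
Conditions: HF·pyridine, pyridine/THF, 0 °C → rt
Reagents that add atoms: none
Why: Fluoride-driven cleavage of the primary silyl ether under buffered, weakly acidic conditions that should leave the three esters, the enone and the allylic alcohols intact.

**Compound list**

1 | 3-methylbut-1-yne | CC(C)C#C | starting material
2 | pinacolborane (4,4,5,5-tetramethyl-1,3,2-dioxaborolane) | CC1(C)OBOC1(C)C | starting material
3 | 2-[(E)-3-methylbut-1-en-1-yl]-4,4,5,5-tetramethyl-1,3,2-dioxaborolane | CC(C)/C=C/B1OC(C)(C)C(C)(C)O1 | intermediate
4 | benzyl alcohol | OCc1ccccc1 | starting material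
5 | benzyl (E)-3-methylbut-1-en-1-yl ether | CC(C)/C=C/OCc1ccccc1 | intermediate
6 | methyl 2-oxo-2H-pyran-3-carboxylate | COC(=O)C1=CC=COC1=O | starting material
7 | methyl (1S,4R,7S,8R)-8-(benzyloxy)-7-isopropyl-3-oxo-2-oxabicyclo[2.2.2]oct-5-ene-4-carboxylate | O(Cc1ccccc1)[C@H]3[C@@]2(C(=O)OC)C=C[C@H](OC2=O)[C@@H]3C(C)C | intermediate
8 | (4S,5S,6R)-6-(benzyloxy)-4-hydroxy-5-isopropylcyclohex-2-ene-1,1-dicarboxylic acid | O(Cc1ccccc1)[C@H]1C(C(=O)O)(C(=O)O)C=C[C@H](O)[C@@H]1C(C)C | intermediate
9 | dimethyl ketal of 10 (6-benzyloxy-4-hydroxy-5-isopropyl-1,1-dimethoxycyclohex-2-ene, configuration as in 10) | O(Cc1ccccc1)[C@H]1C(OC)(OC)C=C[C@H](O)[C@@H]1C(C)C | intermediate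
10 | (4S,5S,6R)-6-(benzyloxy)-4-hydroxy-5-isopropylcyclohex-2-en-1-one | O(Cc1ccccc1)[C@H]1C(=O)C=C[C@H](O)[C@@H]1C(C)C | intermediate
11 | (4S,5S,6R)-6-(benzyloxy)-4-(isobutyryloxy)-5-isopropylcyclohex-2-en-1-one | O(Cc1ccccc1)[C@H]1C(=O)C=C[C@H](OC(=O)C(C)C)[C@@H]1C(C)C | intermediate
12 | (4S,5R,6R)-6-hydroxy-4-(isobutyryloxy)-5-isopropylcyclohex-2-en-1-one | O[C@H]1C(=O)C=C[C@H](OC(=O)C(C)C)[C@@H]1C(C)C | intermediate
13 | 2-[(tert-butyldimethylsilyl)oxy]acetaldehyde | CC(C)(C)[Si](C)(C)OCC=O | starting material
14 | ethyl 2-(triphenyl-λ5-phosphanylidene)propanoate | CCOC(=O)C(C)=P(c1ccccc1)(c1ccccc1)c1ccccc1 | starting material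
15 | ethyl (E)-4-[(tert-butyldimethylsilyl)oxy]-2-methylbut-2-enoate | CCOC(=O)/C(C)=C/CO[Si](C)(C)C(C)(C)C | intermediate
16 | (E)-4-[(tert-butyldimethylsilyl)oxy]-2-methylbut-2-enoic acid | OC(=O)/C(C)=C/CO[Si](C)(C)C(C)(C)C | intermediate
17 | (4S,5S,6R)-6-{[(E)-4-[(tert-butyldimethylsilyl)oxy]-2-methylbut-2-enoyl]oxy}-4-(isobutyryloxy)-5-isopropylcyclohex-2-en-1-one | CC(C)(C)[Si](C)(C)OC/C=C(\C)C(=O)O[C@H]1C(=O)C=C[C@H](OC(=O)C(C)C)[C@@H]1C(C)C | intermediate
18 | (4S,5S,6R)-6-{[(E)-4-[(tert-butyldimethylsilyl)oxy]-2-methylbut-2-enoyl]oxy}-2-(hydroxymethyl)-4-(isobutyryloxy)-5-isopropylcyclohex-2-en-1-one | CC(C)(C)[Si](C)(C)OC/C=C(\C)C(=O)O[C@H]1C(=O)C(CO)=C[C@H](OC(=O)C(C)C)[C@@H]1C(C)C | intermediate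
19 | (4S,5S,6R)-6-{[(E)-4-hydroxy-2-methylbut-2-enoyl]oxy}-2-(hydroxymethyl)-4-(isobutyryloxy)-5-isopropylcyclohex-2-en-1-one (CNP0254776.1) | C/C(=C\CO)C(=O)O[C@H]1C(=O)C(CO)=C[C@H](OC(=O)C(C)C)[C@@H]1C(C)C | target

**Step count and risks**

Total step count: 12. Longest linear sequence: 10 steps (steps 1–7 and 10–12); the side-chain acid takes 2 steps (8–9).

Steps most likely to fail:

1. Step 5 (anodic bis-decarboxylation). After the first decarboxylation the cation is allylic, so solvent capture at the remote terminus (allylic transposition to a dead-end cyclohexenecarboxylic acid) or proton loss may compete with ketal formation. The fallback sets out from 8 and comes back at 10, and uses anionic rather than cationic chemistry. Compound 8 is heated (toluene/pyridine, 90 °C) to lose one CO2 and give (4S,5S,6R)-6-(benzyloxy)-4-hydroxy-5-isopropylcyclohex-2-ene-1-carboxylic acid F1 (C1 epimers). Its trilithium salt (LiN(iPr)2, 3.3 equiv, THF, −78 → −20 °C) is oxygenated with O2 at −78 °C at the α-carbon to give the 1-hydroperoxy acid F2. On acidification (TsOH) F2 should fragment with loss of CO2 and water to enone 10 (oxidative decarboxylation of a carboxylic acid dianion).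

2. Step 11 (late Morita–Baylis–Hillman). The nucleophilic amine in water may cleave or transfer the activated C6 ester, or the hindered C3 may add the catalyst too slowly. The fallback sets out from 17 and comes back at 18, and replaces the organocatalytic aldol by a cross-coupling. α-Iodination of the enone (I2, pyridine, CH2Cl2, 0 °C → rt) gives the 2-iodo derivative of 17 F3. Stille coupling of F3 with (tributylstannyl)methanol (Pd(PPh3)4 cat., dioxane, 80 °C) should deliver 18.

3. Step 3 (key cycloaddition). Facial discrimination by the catalyst may be insufficient with the β-branched enol ether, which would give low enantiomeric purity. The fallback sets out from 5 and comes back at 8, and replaces catalyst control by auxiliary control. 2-Oxo-2H-pyran-3-carboxylic acid is esterified with pantolactone (the enantiomer that delivers the core configuration of 7; DCC, DMAP, CH2Cl2) to the 4,4-dimethyl-2-oxooxolan-3-yl 2-oxo-2H-pyran-3-carboxylate F4. Cycloaddition of F4 with 5 under an achiral Lewis acid (Yb(OTf)3, CH2Cl2, rt) should give the pantolactonyl ester analogue of 7 F5, and the diastereomers are separable by chromatography or crystallisation. LiOH saponification (as in step 4) removes the auxiliary and opens the lactone bridge to give 8.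

Further compounds
F1 | step 5 | (4S,5S,6R)-6-(benzyloxy)-4-hydroxy-5-isopropylcyclohex-2-ene-1-carboxylic acid (C1 epimers) | O(Cc1ccccc1)[C@H]1C(C(=O)O)C=C[C@H](O)[C@@H]1C(C)C
F2 | step 5 | (4S,5S,6R)-6-(benzyloxy)-1-hydroperoxy-4-hydroxy-5-isopropylcyclohex-2-ene-1-carboxylic acid (C1 epimers) | O(Cc1ccccc1)[C@H]1C(OO)(C(=O)O)C=C[C@H](O)[C@@H]1C(C)C
F3 | step 11 | 2-iodo derivative of 17 (stereocenters as in 17) | CC(C)(C)[Si](C)(C)OC/C=C(\C)C(=O)O[C@H]1C(=O)C(I)=C[C@H](OC(=O)C(C)C)[C@@H]1C(C)C
F4 | step 3 | 4,4-dimethyl-2-oxooxolan-3-yl 2-oxo-2H-pyran-3-carboxylate (one enantiomer; the structures of F4 and F5 do not show the hand of the pantolactone) | O=C(OC1C(=O)OCC1(C)C)C1=CC=COC1=O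
F5 | step 3 | 4,4-dimethyl-2-oxooxolan-3-yl ester analogue of 7 (bicyclic core configured as in 7) | O(Cc1ccccc1)[C@H]3[C@@]2(C(=O)OC4C(=O)OCC4(C)C)C=C[C@H](OC2=O)[C@@H]3C(C)C
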